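**Plan**
Retrosynthesis cuts, in order: the O6–acyl bond (acid 25), the C11=C13 and C4=C15 methylene carbons, then C5–C6 and C9–C10 across ring B, giving quinone 2 and silyloxydiene 7.
Forward: ring A enters as the quinone (from phenol 1); ring B closes in the Diels–Alder step; diene 7 comes from aldehyde 3 and acetaldehyde 4 by crossed aldol condensation and O-silylation.
Enabling feature: ring B is flanked by C5–C6 and C9–C10, and ring A carries O at C1, O at C3, sp2 carbon at C4 and the C10 methyl exactly as 2-methoxy-5-methylbenzoquinone does.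
Stereochemistry: a BINOL–titanium Lewis acid sets C10 (absolute); endo addition sets C6 relative to C10; C5 is corrected to trans by epimerisation.
C7 comes from hydroxyl-directed hydrogenation (6α-OH); C1 and C3 come from substrate-controlled hydride delivery (anti to the angular methyl; axial attack).
End game: ester α-methylenation, selective unveiling of O6, Yamaguchi acylation, global desilylation.

Key step: step 4

Numbering: eudesmane numbering throughout (C14 = methyl on C10, C15 on C4, C11–C13 on C7); β is the face of the C10 methyl; 5α-H, 7α-H and 10β-CH3 unless stated.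
Assumption: the BINOL enantiomer is taken to be the one whose complex, by shielding one quinone face, leads to (5R,6R,10R)-8.

Step 1
Reactants: 1 2-methoxy-5-methylphenol
Product: 2 2-methoxy-5-methyl-1,4-benzoquinone
Conditions: (KSO3)2NO (2.2 equiv), KH2PO4, H2O/acetone, 0 → 23 °C
Reagents that add atoms: potassium nitrosodisulfonate, [O]N(S(=O)(=O)[O-])S(=O)(=O)[O-].[K+].[K+]
Why: Teuber oxidation: the nitroxyl radical abstracts the phenolic hydrogen and a second equivalent delivers oxygen to the unsubstituted para carbon, so a phenol with a free para position should give the para-quinone.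

Step 2
Reactants: 3 methyl 4-oxobutanoate; 4 acetaldehyde
Product: 6 methyl (3E)-3-formylpent-3-enoate, via pyrrolidine enamine 5 (not isolated)
Conditions: pyrrolidine (1.05 equiv), K2CO3, Et2O, 0 °C; then 4 (1.5 equiv), AcOH, 0 → 23 °C; H2O
Reagents that add atoms: none
Why: Enamine-mediated crossed aldol condensation: the pre-formed enamine fixes 3 as donor, acetaldehyde is the most electrophilic acceptor, and dehydration through the iminium ion should give the thermodynamically preferred (E)-trisubstituted enal.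

Step 3
Reactants: 6 methyl (3E)-3-formylpent-3-enoate
Product: 7 methyl (3E)-3-[(tert-butyldimethylsilyl)oxymethylidene]pent-4-enoate
Conditions: TBSOTf, Et3N, Et2O, 0 → 23 °C
Reagents that add atoms: tert-butyldimethylsilyl triflate, CC(C)(C)[Si](C)(C)OS(=O)(=O)C(F)(F)F
Why: Silyl dienol ether formation by O-silylation of the aldehyde and γ-deprotonation of the methyl group; the s-trans enal places the silyloxy group trans to the new vinyl group, so the (1E)-diene needed for cycloaddition should predominate.

Step 4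
Reactants: 2 2-methoxy-5-methyl-1,4-benzoquinone; 7 methyl (3E)-3-[(tert-butyldimethylsilyl)oxymethylidene]pent-4-enoate
Product: 8 methyl 6α-(tert-butyldimethylsilyloxy)-3-methoxy-1,4-dioxo-13,15-dinor-5β-eudesma-2,7-dien-12-oate (cis-fused endo adduct; 5R,6R,10R)
Conditions: BINOL/TiCl2(OiPr)2 (20 mol %, ligand of the handedness required for 8), 4 Å molecular sieves, CH2Cl2, −78 → −30 °C
Reagents that add atoms: none
Why: Concerted, asynchronous, endo-selective [4+2] cycloaddition of the Lewis-acid-activated quinone, the closest known reaction type being the chiral titanium- or boron-Lewis-acid-catalysed Diels–Alder reaction of 2-methoxy-5-methylbenzoquinone and related quinones with 1-oxygenated dienes. Ring B (six-membered) closes in one intermolecular cycloaddition event that forms C5–C6 and C9–C10 together. Site selectivity follows from the methoxy group, which deactivates its own double bond by donation so that the methyl-bearing C=C reacts. Regioselectivity follows from five-membered chelation of tetravalent titanium between the C4 carbonyl oxygen and the methoxy oxygen, which makes C10 the electrophilic β-carbon that meets C9, the diene terminus with the largest HOMO coefficient of the 1-silyloxydiene. C5 and C10 are set cis by suprafacial addition, C6 by the endo transition state together with the (E)-silyl enol ether geometry (O6 anti to the angular methyl), and the absolute configuration by the BINOL ligand, which shields one face of the chelated quinone. The step thus needs site, regio, endo and enantioface selectivity, secured respectively by the methoxy donor, the chelate, secondary orbital overlap under Lewis acid catalysis and the chiral ligand.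

Step 5
Reactants: 8 cis-fused adduct
Product: 9 methyl 6α-(tert-butyldimethylsilyloxy)-3-methoxy-1,4-dioxo-13,15-dinor-5α-eudesma-2,7-dien-12-oate (trans-fused; 5S,6R,10R)
Conditions: DBU (10 mol %), CH2Cl2, 0 °C
Reagents that add atoms: none
Why: Base-mediated epimerisation through the C4 enolate: C5 is the only enolisable ring position (C10 is quaternary), and reprotonation should drain the cis adduct into the trans-fused isomer with equatorial O6, the thermodynamic preference typical of angular-methyl quinone adducts, while catalytic base at 0 °C keeps silanolate loss and ester deconjugation slow.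

Step 6
Reactants: 9 trans-fused silyl ether
Product: 10 methyl 6α-hydroxy-3-methoxy-1,4-dioxo-13,15-dinor-5α-eudesma-2,7-dien-12-oate
Conditions: HF·pyridine, pyridine, THF, 0 → 23 °C
Reagents that add atoms: none
Why: Fluoride desilylation in a weakly acidic medium that should leave the vinylogous ester, the β-hydroxy ketone and the methyl ester untouched and frees the C6 hydroxyl as a directing group.

Step 7
Reactants: 10 allylic alcohol
Product: 11 methyl 6α-hydroxy-3-methoxy-1,4-dioxo-13,15-dinoreudesm-2-en-12-oate (7α-H)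
Conditions: H2 (1 atm), [Ir(cod)(PCy3)(py)]PF6 (5 mol %), CH2Cl2, 23 °C
Reagents that add atoms: none
Why: Hydroxyl-directed homogeneous hydrogenation: the cationic iridium centre binds the 6α-hydroxyl and delivers H2 to the α face of C7=C8 (also the face opposite the axial angular methyl), setting C7 with the CH2CO2Me group β and trans to O6, while the electron-poor push–pull C2=C3 bond binds the electrophilic catalyst poorly.

Step 8
Reactants: 11 γ-hydroxy ester
Product: 12 methyl 3-methoxy-1,4-dioxo-6α-(triethylsilyloxy)-13,15-dinoreudesm-2-en-12-oate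
Conditions: TESOTf, 2,6-lutidine, CH2Cl2, −78 °C
Reagents that add atoms: triethylsilyl triflate, CC[Si](CC)(CC)OS(=O)(=O)C(F)(F)F
Why: Silyl triflate silylation at low temperature outruns lactonisation of the γ-hydroxy ester, and the triethylsilyl group is chosen because it can later be removed in the presence of tert-butyldimethylsilyl ethers.

Step 9
Reactants: 12 ene-dione
Product: 13 methyl 3-methoxy-1-oxo-6α-(triethylsilyloxy)-13-noreudesma-2,4(15)-dien-12-oate
Conditions: Cp2Ti(μ-Cl)(μ-CH2)AlMe2 (1.1 equiv), pyridine (cat.), THF/toluene, −40 → 0 °C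
Reagents that add atoms: Tebbe reagent, C[Al](C)C[Ti](Cl)(C1C=CC=C1)C1C=CC=C1
Why: Tebbe methylenation: the non-basic titanium methylidene reacts with the C4 ketone faster than with the hindered vinylogous-ester C1 carbonyl or the methyl ester and cannot enolise C5, so the trans ring fusion and the β-silyloxy group survive.

Step 10
Reactants: 13 dienone
Product: 14 methyl 1β-hydroxy-3-methoxy-6α-(triethylsilyloxy)-13-noreudesma-2,4(15)-dien-12-oate
Conditions: NaBH4, CeCl3·7H2O, MeOH, −40 → 0 °C; aq. NaHCO3 work-up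
Reagents that add atoms: none
Why: Luche reduction (1,2-selective, spares the ester): hydride attacks C1 from the α face, anti to the adjacent axial C10 methyl, giving the 1β (equatorial) alcohol.

Step 11
Reactants: 14 dienyl alcohol
Product: 15 methyl 1β-(tert-butyldimethylsilyloxy)-3-methoxy-6α-(triethylsilyloxy)-13-noreudesma-2,4(15)-dien-12-oate
Conditions: TBSOTf, 2,6-lutidine, CH2Cl2, −78 → 0 °C
Reagents that add atoms: tert-butyldimethylsilyl triflate, CC(C)(C)[Si](C)(C)OS(=O)(=O)C(F)(F)F
Why: Silylation under basic conditions caps the acid-labile allylic C1 alcohol before enol ether hydrolysis, which blocks ionisation of C1–O and allylic transposition in the next step.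

Step 12
Reactants: 15 methoxydiene
Product: 17 methyl 1β-(tert-butyldimethylsilyloxy)-3β-hydroxy-6α-(triethylsilyloxy)-13-noreudesm-4(15)-en-12-oate, via 3-ketone 16 (not isolated)
Conditions: (CO2H)2 (10 mol %), THF/H2O, 0 °C; then CeCl3·7H2O, MeOH, NaBH4, −78 °C
Reagents that add atoms: water, O
Why: Mild acid hydrolysis of the 2-methoxydiene (protonation at C2, water adds at C3) unveils the C3 ketone, which is reduced in the same flask under Luche conditions by axial α-face hydride delivery to the 3β (equatorial) allylic alcohol, so the sensitive α-methylene ketone is never isolated.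

Step 13
Reactants: 17 allylic alcohol
Product: 18 methyl 1β,3β-bis(tert-butyldimethylsilyloxy)-6α-(triethylsilyloxy)-13-noreudesm-4(15)-en-12-oate
Conditions: TBSCl, imidazole, DMF, 23 °C
Reagents that add atoms: tert-butyldimethylsilyl chloride, CC(C)(C)[Si](C)(C)Cl
Why: Standard imidazole-mediated silylation of an unhindered secondary allylic alcohol.

Step 14
Reactants: 18 saturated ester
Product: 21 methyl 1β,3β-bis(tert-butyldimethylsilyloxy)-6α-(triethylsilyloxy)eudesma-4(15),11(13)-dien-12-oate, via Mannich base 19 (not isolated), via trimethylammonium iodide 20 (not isolated)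
Conditions: LiN(iPr)2, THF, −78 °C; Me2N=CH2 I, −78 → 23 °C; then MeI, 23 °C; then aq. NaHCO3
Reagents that add atoms: dimethylmethyleneiminium iodide (Eschenmoser's salt), C=[N+](C)C.[I-]
Why: Ester enolate Mannich reaction with Eschenmoser's salt, exhaustive methylation and Hofmann-type elimination, the standard α-methylenation of esters and lactones; the enolate has no β-leaving group and C7 is not enolisable, so its configuration is kept.

Step 15
Reactants: 21 tris-silyl ether
Product: 22 methyl 1β,3β-bis(tert-butyldimethylsilyloxy)-6α-hydroxyeudesma-4(15),11(13)-dien-12-oate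
Conditions: HF·pyridine, pyridine, THF, 0 °C
Reagents that add atoms: none
Why: Selective desilylation: buffered HF·pyridine cleaves a triethylsilyl ether much faster than secondary tert-butyldimethylsilyl ethers, and the cold, weakly acidic medium should not promote lactonisation of the freed γ-hydroxy acrylate.

Step 16
Reactants: 23 methyl 2-(hydroxymethyl)acrylate
Product: 24 methyl 2-[(tert-butyldimethylsilyloxy)methyl]acrylate
Conditions: TBSCl, imidazole, CH2Cl2, 0 → 23 °C
Reagents that add atoms: tert-butyldimethylsilyl chloride, CC(C)(C)[Si](C)(C)Cl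
Why: Standard silylation of a primary allylic alcohol.

Step 17
Reactants: 24 methyl 2-[(tert-butyldimethylsilyloxy)methyl]acrylate
Product: 25 2-[(tert-butyldimethylsilyloxy)methyl]acrylic acid
Conditions: LiOH, THF/H2O, 0 °C; then 1 M HCl to pH 4
Reagents that add atoms: lithium hydroxide, [Li+].[OH-]
Why: Saponification at 0 °C, where the silyl ether is stable and conjugate addition of hydroxide to the α-substituted acrylate is slow.

Step 18
Reactants: 22 6α-alcohol; 25 2-[(tert-butyldimethylsilyloxy)methyl]acrylic acid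
Product: 27 methyl 1β,3β-bis(tert-butyldimethylsilyloxy)-6α-{2-[(tert-butyldimethylsilyloxy)methyl]acryloyloxy}eudesma-4(15),11(13)-dien-12-oate, via mixed anhydride 26 (not isolated)
Conditions: 2,4,6-trichlorobenzoyl chloride, Et3N, toluene, 23 °C; then 22, DMAP, 23 °C
Reagents that add atoms: none
Why: Yamaguchi esterification: DMAP attacks the mixed anhydride at the less hindered acryloyl carbonyl, and the acylpyridinium should acylate the hindered equatorial 6α-hydroxyl faster than that hydroxyl attacks its own conjugated methyl ester.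

Step 19
Reactants: 27 tris-silyl ester
Product: 28 methyl 1β,3β-dihydroxy-6α-[2-(hydroxymethyl)acryloyloxy]eudesma-4(15),11(13)-dien-12-oate (1R,3S,5S,6S,7S,10R; CNP0247525.1)
Conditions: HF (48 % aq.), MeCN, 0 → 23 °C
Reagents that add atoms: none
Why: Global acidic fluoride desilylation that should leave both acrylate esters, the exocyclic alkene and the O6 ester in place, with no neighbouring free hydroxyl available for acyl migration.

**Compound list**
1 | 2-methoxy-5-methylphenol | COc1ccc(C)cc1O | starting material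
2 | 2-methoxy-5-methyl-1,4-benzoquinone | COC1=CC(=O)C(C)=CC1=O | intermediate
3 | methyl 4-oxobutanoate | COC(=O)CCC=O | starting material
4 | acetaldehyde | CC=O | starting material
5 | methyl (3E)-4-(pyrrolidin-1-yl)but-3-enoate (enamine, formed in the flask) | COC(=O)C/C=C/N1CCCC1 | intermediate
6 | methyl (3E)-3-formylpent-3-enoate | C/C=C(/C=O)CC(=O)OC | intermediate
7 | methyl (3E)-3-[(tert-butyldimethylsilyl)oxymethylidene]pent-4-enoate | C=C/C(CC(=O)OC)=C/O[Si](C)(C)C(C)(C)C | intermediate
8 | methyl 6α-(tert-butyldimethylsilyloxy)-3-methoxy-1,4-dioxo-13,15-dinor-5β-eudesma-2,7-dien-12-oate (cis-fused, 5R,6R,10R) | CC(C)(C)[Si](C)(C)O[C@@H]1[C@@H]2C(=O)C(OC)=CC(=O)[C@]2(C)CC=C1CC(=O)OC | intermediate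
9 | methyl 6α-(tert-butyldimethylsilyloxy)-3-methoxy-1,4-dioxo-13,15-dinor-5α-eudesma-2,7-dien-12-oate (trans-fused, 5S,6R,10R) | CC(C)(C)[Si](C)(C)O[C@@H]1[C@H]2C(=O)C(OC)=CC(=O)[C@]2(C)CC=C1CC(=O)OC | intermediate
10 | methyl 6α-hydroxy-3-methoxy-1,4-dioxo-13,15-dinor-5α-eudesma-2,7-dien-12-oate | O[C@@H]1[C@H]2C(=O)C(OC)=CC(=O)[C@]2(C)CC=C1CC(=O)OC | intermediate
11 | methyl 6α-hydroxy-3-methoxy-1,4-dioxo-13,15-dinoreudesm-2-en-12-oate | O[C@@H]1[C@H]2C(=O)C(OC)=CC(=O)[C@]2(C)CC[C@H]1CC(=O)OC | intermediate
12 | methyl 3-methoxy-1,4-dioxo-6α-(triethylsilyloxy)-13,15-dinoreudesm-2-en-12-oate | CC[Si](CC)(CC)O[C@@H]1[C@H]2C(=O)C(OC)=CC(=O)[C@]2(C)CC[C@H]1CC(=O)OC | intermediate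
13 | methyl 3-methoxy-1-oxo-6α-(triethylsilyloxy)-13-noreudesma-2,4(15)-dien-12-oate | CC[Si](CC)(CC)O[C@@H]1[C@H]2C(=C)C(OC)=CC(=O)[C@]2(C)CC[C@H]1CC(=O)OC | intermediate
14 | methyl 1β-hydroxy-3-methoxy-6α-(triethylsilyloxy)-13-noreudesma-2,4(15)-dien-12-oate | CC[Si](CC)(CC)O[C@@H]1[C@H]2C(=C)C(OC)=C[C@@H](O)[C@]2(C)CC[C@H]1CC(=O)OC | intermediate
15 | methyl 1β-(tert-butyldimethylsilyloxy)-3-methoxy-6α-(triethylsilyloxy)-13-noreudesma-2,4(15)-dien-12-oate | CC[Si](CC)(CC)O[C@@H]1[C@H]2C(=C)C(OC)=C[C@@H](O[Si](C)(C)C(C)(C)C)[C@]2(C)CC[C@H]1CC(=O)OC | intermediate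
16 | methyl 1β-(tert-butyldimethylsilyloxy)-3-oxo-6α-(triethylsilyloxy)-13-noreudesm-4(15)-en-12-oate (formed in the flask) | CC[Si](CC)(CC)O[C@@H]1[C@H]2C(=C)C(=O)C[C@@H](O[Si](C)(C)C(C)(C)C)[C@]2(C)CC[C@H]1CC(=O)OC | intermediate
17 | methyl 1β-(tert-butyldimethylsilyloxy)-3β-hydroxy-6α-(triethylsilyloxy)-13-noreudesm-4(15)-en-12-oate | CC[Si](CC)(CC)O[C@@H]1[C@H]2C(=C)[C@@H](O)C[C@@H](O[Si](C)(C)C(C)(C)C)[C@]2(C)CC[C@H]1CC(=O)OC | intermediate
18 | methyl 1β,3β-bis(tert-butyldimethylsilyloxy)-6α-(triethylsilyloxy)-13-noreudesm-4(15)-en-12-oate | CC[Si](CC)(CC)O[C@@H]1[C@H]2C(=C)[C@@H](O[Si](C)(C)C(C)(C)C)C[C@@H](O[Si](C)(C)C(C)(C)C)[C@]2(C)CC[C@H]1CC(=O)OC | intermediate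
19 | methyl 1β,3β-bis(tert-butyldimethylsilyloxy)-13-(dimethylamino)-6α-(triethylsilyloxy)eudesm-4(15)-en-12-oate (Mannich base, C11 epimers, formed in the flask) | CC[Si](CC)(CC)O[C@@H]1[C@H]2C(=C)[C@@H](O[Si](C)(C)C(C)(C)C)C[C@@H](O[Si](C)(C)C(C)(C)C)[C@]2(C)CC[C@H]1C(CN(C)C)C(=O)OC | intermediate
20 | N,N,N-trimethylammonium iodide of 19 (formed in the flask) | CC[Si](CC)(CC)O[C@@H]1[C@H]2C(=C)[C@@H](O[Si](C)(C)C(C)(C)C)C[C@@H](O[Si](C)(C)C(C)(C)C)[C@]2(C)CC[C@H]1C(C[N+](C)(C)C)C(=O)OC.[I-] | intermediate
21 | methyl 1β,3β-bis(tert-butyldimethylsilyloxy)-6α-(triethylsilyloxy)eudesma-4(15),11(13)-dien-12-oate | CC[Si](CC)(CC)O[C@@H]1[C@H]2C(=C)[C@@H](O[Si](C)(C)C(C)(C)C)C[C@@H](O[Si](C)(C)C(C)(C)C)[C@]2(C)CC[C@H]1C(=C)C(=O)OC | intermediate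
22 | methyl 1β,3β-bis(tert-butyldimethylsilyloxy)-6α-hydroxyeudesma-4(15),11(13)-dien-12-oate | O[C@@H]1[C@H]2C(=C)[C@@H](O[Si](C)(C)C(C)(C)C)C[C@@H](O[Si](C)(C)C(C)(C)C)[C@]2(C)CC[C@H]1C(=C)C(=O)OC | intermediate
23 | methyl 2-(hydroxymethyl)acrylate | C=C(CO)C(=O)OC | starting material
24 | methyl 2-[(tert-butyldimethylsilyloxy)methyl]acrylate | C=C(CO[Si](C)(C)C(C)(C)C)C(=O)OC | intermediate
25 | 2-[(tert-butyldimethylsilyloxy)methyl]acrylic acid | C=C(CO[Si](C)(C)C(C)(C)C)C(=O)O | intermediate
26 | 2-[(tert-butyldimethylsilyloxy)methyl]acrylic 2,4,6-trichlorobenzoic anhydride (formed in the flask) | C=C(CO[Si](C)(C)C(C)(C)C)C(=O)OC(=O)c1c(Cl)cc(Cl)cc1Cl | intermediate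
27 | methyl 1β,3β-bis(tert-butyldimethylsilyloxy)-6α-{2-[(tert-butyldimethylsilyloxy)methyl]acryloyloxy}eudesma-4(15),11(13)-dien-12-oate | C=C(CO[Si](C)(C)C(C)(C)C)C(=O)O[C@@H]1[C@H]2C(=C)[C@@H](O[Si](C)(C)C(C)(C)C)C[C@@H](O[Si](C)(C)C(C)(C)C)[C@]2(C)CC[C@H]1C(=C)C(=O)OC | intermediate
28 | methyl (1R,3S,5S,6S,7S,10R)-1β,3β-dihydroxy-6α-[2-(hydroxymethyl)acryloyloxy]eudesma-4(15),11(13)-dien-12-oate | C=C(CO)C(=O)O[C@@H]1[C@H]2C(=C)[C@@H](O)C[C@@H](O)[C@]2(C)CC[C@H]1C(=C)C(=O)OC | target

**Count**
Total: 19 steps. Longest linear sequence: 16 steps (3 → 28 through steps 2–15, 18 and 19).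

**Steps most likely to fail**

Step 4. What may go wrong: loss of enantioface discrimination if the quinone binds titanium through one oxygen only, or Lewis-acid-induced Mukaiyama–Michael addition and desilylation of the dienol ether in place of cycloaddition. The fallback replaces asymmetric catalysis by resolution and sets out from 2 and 7. These are combined with achiral, chelating SnCl4 in CH2Cl2 at −78 °C, or simply heated in toluene if any Lewis acid attacks the diene. This gives 8 as a racemate, that is, together with its mirror image methyl (5S,6S,10S)-6-(tert-butyldimethylsilyloxy)-3-methoxy-1,4-dioxo-13,15-dinoreudesma-2,7-dien-12-oate F1. Epimerisation as in step 5 then gives 9 together with its enantiomer, the trans-fused (5R,6S,10S) ene-dione F2. Preparative HPLC on an amylose tris(3,5-dimethylphenylcarbamate) phase separates the two, and the route is rejoined at 9.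

Step 5. What may go wrong: expulsion of silanolate from C6 out of the C4 enolate (vinylogous to C7=C8), or an equilibrium that stops short of the trans isomer. The fallback changes the order of events and sets out from 8. The silyl group is removed first (HF·pyridine, THF) to give the cis-fused alcohol methyl 6α-hydroxy-3-methoxy-1,4-dioxo-13,15-dinor-5β-eudesma-2,7-dien-12-oate F3, whose hydroxyl is a far poorer leaving group than a silanolate. This alcohol is equilibrated on neutral Al2O3 or with a trace of DBU; the trans isomer, held by a hydrogen bond from the equatorial 6-OH to the C4 carbonyl, is 10, where the route is rejoined.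

Step 12. What may go wrong: acid-promoted β-elimination of the C1 silyloxy group, migration of the exocyclic alkene into conjugation, or dimerisation of the cross-conjugated α-methylene ketone before it is reduced. The fallback masks the methylene as a Peterson precursor, so that no α-methylene ketone ever forms; it sets out from 12 and replaces steps 9–13.
- Me3SiCH2Li/CeCl3 (THF, −78 °C) adds to the C4 ketone to give methyl 4-hydroxy-3-methoxy-1-oxo-6α-(triethylsilyloxy)-15-(trimethylsilyl)-13-noreudesm-2-en-12-oate F4 (C4 epimers, both converge later).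
- Luche reduction gives the 1β-alcohol methyl 1β,4-dihydroxy-3-methoxy-6α-(triethylsilyloxy)-15-(trimethylsilyl)-13-noreudesm-2-en-12-oate F5.
- TBSOTf/2,6-lutidine at −78 °C silylates the secondary hydroxyl only, giving the 1β-(tert-butyldimethylsilyl) ether F6.
- Oxalic acid in wet THF hydrolyses the enol ether to the α-hydroxy ketone methyl 1β-(tert-butyldimethylsilyloxy)-4-hydroxy-3-oxo-6α-(triethylsilyloxy)-15-(trimethylsilyl)-13-noreudesman-12-oate F7.
- NaBH4 reduces it by axial attack to the 3β-alcohol F8.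
- TBSCl/imidazole gives the 1β,3β-bis(tert-butyldimethylsilyl) ether F9.
- KN(SiMe3)2 (THF, 0 °C) triggers syn-Peterson elimination of the tertiary β-silyl alkoxide to the exocyclic alkene, which is 18, where the route is rejoined.

**Further compounds**
F1 | step 4 | methyl (5S,6S,10S)-6-(tert-butyldimethylsilyloxy)-3-methoxy-1,4-dioxo-13,15-dinoreudesma-2,7-dien-12-oate (enantiomer of 8) | CC(C)(C)[Si](C)(C)O[C@H]1[C@H]2C(=O)C(OC)=CC(=O)[C@@]2(C)CC=C1CC(=O)OC
F2 | step 4 | trans-fused (5R,6S,10S) ene-dione (enantiomer of 9) | CC(C)(C)[Si](C)(C)O[C@H]1[C@@H]2C(=O)C(OC)=CC(=O)[C@@]2(C)CC=C1CC(=O)OC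
F3 | step 5 | methyl 6α-hydroxy-3-methoxy-1,4-dioxo-13,15-dinor-5β-eudesma-2,7-dien-12-oate | O[C@@H]1[C@@H]2C(=O)C(OC)=CC(=O)[C@]2(C)CC=C1CC(=O)OC
F4 | step 12 | methyl 4-hydroxy-3-methoxy-1-oxo-6α-(triethylsilyloxy)-15-(trimethylsilyl)-13-noreudesm-2-en-12-oate | CC[Si](CC)(CC)O[C@@H]1[C@H]2C(O)(C[Si](C)(C)C)C(OC)=CC(=O)[C@]2(C)CC[C@H]1CC(=O)OC
F5 | step 12 | methyl 1β,4-dihydroxy-3-methoxy-6α-(triethylsilyloxy)-15-(trimethylsilyl)-13-noreudesm-2-en-12-oate | CC[Si](CC)(CC)O[C@@H]1[C@H]2C(O)(C[Si](C)(C)C)C(OC)=C[C@@H](O)[C@]2(C)CC[C@H]1CC(=O)OC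
F6 | step 12 | 1β-(tert-butyldimethylsilyl) ether of F5 | CC[Si](CC)(CC)O[C@@H]1[C@H]2C(O)(C[Si](C)(C)C)C(OC)=C[C@@H](O[Si](C)(C)C(C)(C)C)[C@]2(C)CC[C@H]1CC(=O)OC
F7 | step 12 | methyl 1β-(tert-butyldimethylsilyloxy)-4-hydroxy-3-oxo-6α-(triethylsilyloxy)-15-(trimethylsilyl)-13-noreudesman-12-oate | CC[Si](CC)(CC)O[C@@H]1[C@H]2C(O)(C[Si](C)(C)C)C(=O)C[C@@H](O[Si](C)(C)C(C)(C)C)[C@]2(C)CC[C@H]1CC(=O)OC
F8 | step 12 | 3β-alcohol from F7 | CC[Si](CC)(CC)O[C@@H]1[C@H]2C(O)(C[Si](C)(C)C)[C@@H](O)C[C@@H](O[Si](C)(C)C(C)(C)C)[C@]2(C)CC[C@H]1CC(=O)OC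
F9 | step 12 | 1β,3β-bis(tert-butyldimethylsilyl) ether from F8 | CC[Si](CC)(CC)O[C@@H]1[C@H]2C(O)(C[Si](C)(C)C)[C@@H](O[Si](C)(C)C(C)(C)C)C[C@@H](O[Si](C)(C)C(C)(C)C)[C@]2(C)CC[C@H]1CC(=O)OC
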